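**Plan**
- Retrosynthesis: first the two amide C–N bonds are cut (one diacid, two equivalents of protected agmatine), then the C5–vinyl bond (bromination para to O1, Heck reaction), and last the two bonds that tie the benzo ring A to the heterocycle, O1–C7a and C3–C3a.
- Enabling feature: ring A is joined to the dihydrofuran ring B only through the adjacent carbons C7a and C3a and has H at C7, so it can enter as a symmetric 1,2-benzdiyne equivalent (a 2-silyl-1,3-bis(triflyloxy)benzene). O1–C2–C3–C(=O) is an aldol unit, nucleophilic at C3 as a ketene silyl acetal and at O1 as an alkoxide.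
- Forward: β-keto ester, (R)-β-hydroxy ester, bis-silyl ketene acetal, then a fluoride-triggered aryne relay that closes ring B onto ring A in one operation. The second triflate and both silyl groups leave within that cascade; C5 bromination, Heck reaction, acidolysis, double amidation and Boc removal follow.
- Stereochemistry: C2 comes from a Noyori–Ikariya transfer hydrogenation and is not touched again. C3 is an epimerisable α-aryl ester centre set trans to the C2 aryl group by thermodynamic control. The alkene is E from the Heck reaction.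

Key step: step 5

Remark: the free base drawn is obtained by neutralising the bis(trifluoroacetate) from the last step on a hydroxide-form resin, and 2-(trimethylsilyl)-1,3-phenylene bis(trifluoromethanesulfonate) is taken as a catalogue aryne precursor (otherwise accessible from 2-bromoresorcinol by O-silylation, bromine–lithium exchange with retro-Brook shift and triflation).

**Route**

Step 1
Reactants: 1 4-tert-butoxybenzaldehyde; 2 tert-butyl acetate
Product: 3 tert-butyl 3-(4-tert-butoxyphenyl)-3-hydroxypropanoate (racemic)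
Conditions: LDA (1.1 equiv), THF, −78 °C, then 1; AcOH quench at −78 °C
Reagents that add atoms: none
Why: Aldol addition of the lithium ester enolate to a non-enolisable aromatic aldehyde, whose racemic carbinol centre is erased in step 2.

Step 2
Reactants: 3 tert-butyl 3-(4-tert-butoxyphenyl)-3-hydroxypropanoate
Product: 4 tert-butyl 3-(4-tert-butoxyphenyl)-3-oxopropanoate
Conditions: Dess–Martin periodinane (1.2 equiv), CH2Cl2, 0 °C to rt
Reagents that add atoms: none
Why: Dess–Martin oxidation of a benzylic β-hydroxy ester to the β-keto ester under near-neutral conditions that should leave the tert-butyl ether and ester intact.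

Step 3
Reactants: 4 tert-butyl 3-(4-tert-butoxyphenyl)-3-oxopropanoate
Product: 5 tert-butyl (3R)-3-(4-tert-butoxyphenyl)-3-hydroxypropanoate
Conditions: RuCl(p-cymene)[(R,R)-TsDPEN] (1 mol %), HCO2H/Et3N (5:2), DMF, 40 °C
Reagents that add atoms: none
Why: Noyori–Ikariya asymmetric transfer hydrogenation of an aryl ketone, in which the CH/π contact between the p-cymene ligand and the substrate aryl ring selects one carbonyl face, so that the (R,R)-ligand should give the (R)-carbinol as it does with acetophenone.

Step 4
Reactants: 5 tert-butyl (3R)-3-(4-tert-butoxyphenyl)-3-hydroxypropanoate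
Product: 6 [(3R)-1-tert-butoxy-3-(4-tert-butoxyphenyl)-3-(trimethylsilyloxy)prop-1-en-1-yl]oxytrimethylsilane (E/Z mixture, used crude)
Conditions: LDA (2.2 equiv), THF, −78 to −30 °C; TMSCl (2.6 equiv), −78 °C to rt; evaporation, pentane, filtration under argon
Reagents that add atoms: chlorotrimethylsilane, C[Si](C)(C)Cl
Why: The Fráter–Seebach dianion (alkoxide plus ester enolate, which cannot eliminate because oxide is no leaving group) is silylated on both oxygens to give the silyl ether and the O-silyl ketene acetal, without touching the carbinol centre that becomes C2.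

Step 5
Reactants: 6 [(3R)-1-tert-butoxy-3-(4-tert-butoxyphenyl)-3-(trimethylsilyloxy)prop-1-en-1-yl]oxytrimethylsilane; 7 2-(trimethylsilyl)-1,3-phenylene bis(trifluoromethanesulfonate)
Product: 12 tert-butyl (2R,3R)-2-(4-tert-butoxyphenyl)-2,3-dihydro-1-benzofuran-3-carboxylate, via 3-(triflyloxy)benzyne 8 (not isolated), via benzocyclobutene silyl ketal 9 (not isolated), via side-chain aryne 10 (not isolated), via cis C3 epimer 11 (not isolated)
Conditions: CsF (4 equiv), MeCN, rt, 7 (1.0 equiv) added over 2 h to 6 (1.3 equiv); then DBU (0.3 equiv), 40 °C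
Reagents that add atoms: none
Why: Proposed new method: fluoride removes the C-silyl group of 7 to give 3-(triflyloxy)benzyne 8, the nucleophilic β-carbon of ketene acetal 6 bonds to the aryne carbon remote from the triflate and the oxocarbenium carbon closes onto the other one (polar [2+2], C3–C3a formed, ketal 9), a second fluoride cleaves the ketal O–Si bond so that the alkoxide collapses to the ester in a Grob fragmentation that breaks the four-ring C–C(aryl) bond and expels the neighbouring triflate to give aryne 10 at C7a–C7, and the fluoride-liberated C2 alkoxide adds to C7a (O1–C7a formed) before the C7 anion is protonated by acetonitrile. The closest known reaction type is the [2+2]/Grob-fragmentation relay of 3-triflyloxyarynes with ketene silyl acetals, in which the second aryne is trapped by an external partner, together with the ordinary addition of alkoxides to arynes; new are the tethered oxygen trap and the stereodefined β-silyloxy acetal. The transient cyclobutene ring arises by stepwise polar [2+2] closure and is opened again, and the dihydrofuran ring B closes by 5-exo-dig attack of the alkoxide on the aryne, the only mode the two-atom tether allows. C2 is carried over unchanged from 5 because no bond to it is made or broken, and C3, an enolisable α-aryl ester centre, is set by thermodynamic control when the DBU finish converts cis epimer 11 into the trans isomer with the C2 aryl and C3 ester groups on opposite faces. The step needs the two new bonds on adjacent carbons of ring A and no scrambling of C2: the triflate polarises aryne 8 and then acts as the leaving group that moves the triple bond next to the first bond, the symmetry of 7 and the absence of other ring A substituents make a carbon-first and an oxygen-first sequence converge on the same product, and ring opening of the product enolate would be the reverse of a 5-endo-trig closure, for which the C2–O1 bond is badly aligned. Elimination of silanolate from a prematurely desilylated acetal and capture of aryne 10 by a second acetal should be held back by the sparingly soluble fluoride, the slow addition of 7 and the intramolecular nature of the oxygen trap.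

Step 6
Reactants: 12 tert-butyl (2R,3R)-2-(4-tert-butoxyphenyl)-2,3-dihydro-1-benzofuran-3-carboxylate
Product: 13 tert-butyl (2R,3R)-5-bromo-2-(4-tert-butoxyphenyl)-2,3-dihydro-1-benzofuran-3-carboxylate
Conditions: NBS (1.05 equiv), MeCN, 0 °C to rt, dark
Reagents that add atoms: N-bromosuccinimide, O=C1CCC(=O)N1Br
Why: Polar electrophilic aromatic bromination in which the ring oxygen O1 directs to its para position C5 on ring A, whereas the C2 aryl ring offers only positions ortho to a bulky, twisted tert-butoxy group.

Step 7
Reactants: 13 tert-butyl (2R,3R)-5-bromo-2-(4-tert-butoxyphenyl)-2,3-dihydro-1-benzofuran-3-carboxylate; 14 tert-butyl acrylate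
Product: 15 tert-butyl (2R,3R)-5-[(E)-3-tert-butoxy-3-oxoprop-1-en-1-yl]-2-(4-tert-butoxyphenyl)-2,3-dihydro-1-benzofuran-3-carboxylate
Conditions: Pd2(dba)3 (1.5 mol %), [HP(t-Bu)3]BF4 (6 mol %), Cy2NMe (1.2 equiv), 14 (1.5 equiv), dioxane, rt to 40 °C
Reagents that add atoms: none
Why: Mizoroki–Heck reaction in which oxidative addition of the aryl bromide to zerovalent palladium, syn insertion of the acrylate and syn β-hydride elimination give the E-alkene, under amine-base conditions near room temperature that should spare the epimerisable C3 centre.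

Step 8
Reactants: 15 tert-butyl (2R,3R)-5-[(E)-3-tert-butoxy-3-oxoprop-1-en-1-yl]-2-(4-tert-butoxyphenyl)-2,3-dihydro-1-benzofuran-3-carboxylate
Product: 16 (2R,3R)-5-[(E)-2-carboxyethenyl]-2-(4-hydroxyphenyl)-2,3-dihydro-1-benzofuran-3-carboxylic acid
Conditions: TFA/CH2Cl2 (1:2), 0 °C to rt, N2 sweep
Reagents that add atoms: none
Why: Acidolysis with loss of isobutene cleaves both tert-butyl esters and the aryl tert-butyl ether in one operation, and since the C3 carboxylic acid does not enolise in acid both stereocentres should be retained.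

Step 9
Reactants: 17 butane-1,4-diamine; 18 N,N'-bis(tert-butoxycarbonyl)-1H-pyrazole-1-carboxamidine
Product: 19 N-(4-aminobutyl)-N',N''-bis(tert-butoxycarbonyl)guanidine
Conditions: 17 (5 equiv), CH2Cl2, rt; aqueous wash
Reagents that add atoms: none
Why: Guanylation by addition–elimination at the amidine carbon with loss of pyrazole, the excess diamine ensuring that only one amino group reacts.

Step 10
Reactants: 16 (2R,3R)-5-[(E)-2-carboxyethenyl]-2-(4-hydroxyphenyl)-2,3-dihydro-1-benzofuran-3-carboxylic acid; 19 N-(4-aminobutyl)-N',N''-bis(tert-butoxycarbonyl)guanidine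
Product: 20 (2R,3R)-N-{4-[N',N''-bis(tert-butoxycarbonyl)guanidino]butyl}-5-[(E)-3-({4-[N',N''-bis(tert-butoxycarbonyl)guanidino]butyl}amino)-3-oxoprop-1-en-1-yl]-2-(4-hydroxyphenyl)-2,3-dihydro-1-benzofuran-3-carboxamide
Conditions: 19 (2.3 equiv), N,N'-diisopropylcarbodiimide (2.4 equiv), HOBt (2.4 equiv), DMF, 0 °C to rt
Reagents that add atoms: none
Why: Carbodiimide/HOBt amide coupling at both carboxyl groups, in which the primary amine should outcompete the free phenol and any epimerisation of the activated C3 ester would return to the favoured trans isomer.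

Step 11
Reactants: 20 the tetra-Boc bis-amide of step 10
Product: 21 (2R,3R)-N-(4-guanidinobutyl)-5-{(E)-3-[(4-guanidinobutyl)amino]-3-oxoprop-1-en-1-yl}-2-(4-hydroxyphenyl)-2,3-dihydro-1-benzofuran-3-carboxamide (target)
Conditions: TFA/CH2Cl2 (1:1), rt; isolation as the bis(trifluoroacetate), then hydroxide-form anion-exchange resin
Reagents that add atoms: none
Why: Acidolytic removal of the four Boc groups with loss of isobutene and carbon dioxide frees both guanidines without affecting the amides, the E-alkene or the stereocentres.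

**Compound list**
1 | 4-tert-butoxybenzaldehyde | CC(C)(C)Oc1ccc(C=O)cc1 | starting material
2 | tert-butyl acetate | CC(=O)OC(C)(C)C | starting material
3 | tert-butyl 3-(4-tert-butoxyphenyl)-3-hydroxypropanoate (racemic) | CC(C)(C)OC(=O)CC(O)c1ccc(OC(C)(C)C)cc1 | intermediate
4 | tert-butyl 3-(4-tert-butoxyphenyl)-3-oxopropanoate | CC(C)(C)OC(=O)CC(=O)c1ccc(OC(C)(C)C)cc1 | intermediate
5 | tert-butyl (3R)-3-(4-tert-butoxyphenyl)-3-hydroxypropanoate | CC(C)(C)OC(=O)C[C@H](c1ccc(OC(C)(C)C)cc1)O | intermediate
6 | [(3R)-1-tert-butoxy-3-(4-tert-butoxyphenyl)-3-(trimethylsilyloxy)prop-1-en-1-yl]oxytrimethylsilane (E/Z mixture) | CC(C)(C)OC(O[Si](C)(C)C)=C[C@H](c1ccc(OC(C)(C)C)cc1)O[Si](C)(C)C | intermediate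
7 | 2-(trimethylsilyl)-1,3-phenylene bis(trifluoromethanesulfonate) | C[Si](C)(C)c1c(OS(=O)(=O)C(F)(F)F)cccc1OS(=O)(=O)C(F)(F)F | starting material
8 | 3-(trifluoromethanesulfonyloxy)benzyne | O=S(=O)(OC1=CC=CC#C1)C(F)(F)F | intermediate
9 | 8-tert-butoxy-7-[(R)-(4-tert-butoxyphenyl)(trimethylsilyloxy)methyl]-8-(trimethylsilyloxy)bicyclo[4.2.0]octa-1,3,5-trien-2-yl trifluoromethanesulfonate (mixture at C7 and C8) | CC(C)(C)OC1(O[Si](C)(C)C)C([C@H](c2ccc(OC(C)(C)C)cc2)O[Si](C)(C)C)c2cccc(OS(=O)(=O)C(F)(F)F)c21 | intermediate
10 | tert-butyl (3R)-3-(4-tert-butoxyphenyl)-2-(2,3-didehydrophenyl)-3-(trimethylsilyloxy)propanoate (C2 epimers) | CC(C)(C)OC(=O)C([C@H](c1ccc(OC(C)(C)C)cc1)O[Si](C)(C)C)C1=CC=CC#C1 | intermediate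
11 | tert-butyl (2R,3S)-2-(4-tert-butoxyphenyl)-2,3-dihydro-1-benzofuran-3-carboxylate (cis) | c1ccc2c(c1)[C@H](C(=O)OC(C)(C)C)[C@H](c1ccc(OC(C)(C)C)cc1)O2 | intermediate
12 | tert-butyl (2R,3R)-2-(4-tert-butoxyphenyl)-2,3-dihydro-1-benzofuran-3-carboxylate (trans) | c1ccc2c(c1)[C@@H](C(=O)OC(C)(C)C)[C@H](c1ccc(OC(C)(C)C)cc1)O2 | intermediate
13 | tert-butyl (2R,3R)-5-bromo-2-(4-tert-butoxyphenyl)-2,3-dihydro-1-benzofuran-3-carboxylate | Brc1ccc2c(c1)[C@@H](C(=O)OC(C)(C)C)[C@H](c1ccc(OC(C)(C)C)cc1)O2 | intermediate
14 | tert-butyl acrylate | C=CC(=O)OC(C)(C)C | starting material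
15 | tert-butyl (2R,3R)-5-[(E)-3-tert-butoxy-3-oxoprop-1-en-1-yl]-2-(4-tert-butoxyphenyl)-2,3-dihydro-1-benzofuran-3-carboxylate | CC(C)(C)OC(=O)/C=C/c1ccc2c(c1)[C@@H](C(=O)OC(C)(C)C)[C@H](c1ccc(OC(C)(C)C)cc1)O2 | intermediate
16 | (2R,3R)-5-[(E)-2-carboxyethenyl]-2-(4-hydroxyphenyl)-2,3-dihydro-1-benzofuran-3-carboxylic acid | OC(=O)/C=C/c1ccc2c(c1)[C@@H](C(=O)O)[C@H](c1ccc(O)cc1)O2 | intermediate
17 | butane-1,4-diamine | NCCCCN | starting material
18 | N,N'-bis(tert-butoxycarbonyl)-1H-pyrazole-1-carboxamidine | CC(C)(C)OC(=O)NC(=NC(=O)OC(C)(C)C)n1cccn1 | starting material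
19 | N-(4-aminobutyl)-N',N''-bis(tert-butoxycarbonyl)guanidine | NCCCCNC(=NC(=O)OC(C)(C)C)NC(=O)OC(C)(C)C | intermediate
20 | (2R,3R)-N-{4-[N',N''-bis(tert-butoxycarbonyl)guanidino]butyl}-5-[(E)-3-({4-[N',N''-bis(tert-butoxycarbonyl)guanidino]butyl}amino)-3-oxoprop-1-en-1-yl]-2-(4-hydroxyphenyl)-2,3-dihydro-1-benzofuran-3-carboxamide | CC(C)(C)OC(=O)NC(=NC(=O)OC(C)(C)C)NCCCCNC(=O)/C=C/c1ccc2c(c1)[C@@H](C(=O)NCCCCNC(=NC(=O)OC(C)(C)C)NC(=O)OC(C)(C)C)[C@H](c1ccc(O)cc1)O2 | intermediate
21 | (2R,3R)-N-(4-guanidinobutyl)-5-{(E)-3-[(4-guanidinobutyl)amino]-3-oxoprop-1-en-1-yl}-2-(4-hydroxyphenyl)-2,3-dihydro-1-benzofuran-3-carboxamide | NC(N)=NCCCCNC(=O)/C=C/c1ccc2c(c1)[C@@H](C(=O)NCCCCN=C(N)N)[C@H](c1ccc(O)cc1)O2 | target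

**Count and risks**
Total step count: 11. Longest linear sequence: 10 steps (steps 1 to 8, then 10 and 11); step 9 is a one-step side branch.

Steps most likely to fail:

1. Step 5 (proposed new method). Fluoride may desilylate the ketene acetal before the cycloaddition, after which silanolate is eliminated. The second aryne may be intercepted by an external partner before the oxygen is unmasked. The aryl anion next to the triflate may be protonated instead of losing triflate, and the base finish may erode C2 through ring opening. The fallback uses known chemistry, sets out from 4 and returns at 12. Copper-catalysed domino C-arylation/O-arylation of β-keto ester 4 with commercial 1-bromo-2-iodobenzene (CuI, K2CO3, THF, 100 °C) forms the same two ring A bonds at the ketone oxidation level. The C3–C3a bond forms first at the iodide carbon to give tert-butyl 2-(2-bromophenyl)-3-(4-tert-butoxyphenyl)-3-oxopropanoate F1 (not isolated), and the O1–C7a bond then forms at the bromide carbon to give tert-butyl 2-(4-tert-butoxyphenyl)-1-benzofuran-3-carboxylate F2. Dissolving-metal reduction of the furan double bond (Mg, MeOH/THF) should give racemic trans tert-butyl 2-(4-tert-butoxyphenyl)-2,3-dihydro-1-benzofuran-3-carboxylate F3. Preparative chromatography on a chiral stationary phase then delivers 12.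

2. Step 4. The second deprotonation of the aggregated alkoxide may be slow and incomplete, the enolate may be silylated on carbon instead of oxygen, and the labile product may hydrolyse during isolation. The fallback sets out from 5 and returns at 6. The hydroxyl group is capped first (TMSCl, imidazole, CH2Cl2) to give tert-butyl (3R)-3-(4-tert-butoxyphenyl)-3-(trimethylsilyloxy)propanoate F4. This silyl ether is then enolised with LDA in the presence of TMSCl (internal quench, THF, −78 °C), so that no free enolate accumulates, and gives 6.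

3. Step 10. The two carboxyl groups may be acylated at unequal rates because the C3 carboxyl is hindered, the slow O-acylisourea may rearrange to an N-acylurea, and the free phenol may be acylated to give oligomers. The fallback sets out from 13 and returns at 20, replacing the second amidation by a C–C coupling. Acidolysis of 13 (TFA/CH2Cl2) gives (2R,3R)-5-bromo-2-(4-hydroxyphenyl)-2,3-dihydro-1-benzofuran-3-carboxylic acid F5. A single amidation with 19 (N,N'-diisopropylcarbodiimide, HOBt, DMF) gives (2R,3R)-N-{4-[N',N''-bis(tert-butoxycarbonyl)guanidino]butyl}-5-bromo-2-(4-hydroxyphenyl)-2,3-dihydro-1-benzofuran-3-carboxamide F6. A Heck reaction under the step 7 conditions with N-{4-[N',N''-bis(tert-butoxycarbonyl)guanidino]butyl}acrylamide F7 (from 19 and acryloyl chloride, Et3N, CH2Cl2, 0 °C) then gives 20.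

**Further compounds**
F1 | step 5 | tert-butyl 2-(2-bromophenyl)-3-(4-tert-butoxyphenyl)-3-oxopropanoate | CC(C)(C)OC(=O)C(c1ccccc1Br)C(=O)c1ccc(OC(C)(C)C)cc1
F2 | step 5 | tert-butyl 2-(4-tert-butoxyphenyl)-1-benzofuran-3-carboxylate | CC(C)(C)OC(=O)c1c(-c2ccc(OC(C)(C)C)cc2)oc2ccccc12
F3 | step 5 | racemic trans tert-butyl 2-(4-tert-butoxyphenyl)-2,3-dihydro-1-benzofuran-3-carboxylate | c1ccc2c(c1)[C@@H](C(=O)OC(C)(C)C)[C@H](c1ccc(OC(C)(C)C)cc1)O2.c1ccc2c(c1)[C@H](C(=O)OC(C)(C)C)[C@@H](c1ccc(OC(C)(C)C)cc1)O2
F4 | step 4 | tert-butyl (3R)-3-(4-tert-butoxyphenyl)-3-(trimethylsilyloxy)propanoate | CC(C)(C)OC(=O)C[C@H](c1ccc(OC(C)(C)C)cc1)O[Si](C)(C)C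
F5 | step 10 | (2R,3R)-5-bromo-2-(4-hydroxyphenyl)-2,3-dihydro-1-benzofuran-3-carboxylic acid | Brc1ccc2c(c1)[C@@H](C(=O)O)[C@H](c1ccc(O)cc1)O2
F6 | step 10 | (2R,3R)-N-{4-[N',N''-bis(tert-butoxycarbonyl)guanidino]butyl}-5-bromo-2-(4-hydroxyphenyl)-2,3-dihydro-1-benzofuran-3-carboxamide | Brc1ccc2c(c1)[C@@H](C(=O)NCCCCNC(=NC(=O)OC(C)(C)C)NC(=O)OC(C)(C)C)[C@H](c1ccc(O)cc1)O2
F7 | step 10 | N-{4-[N',N''-bis(tert-butoxycarbonyl)guanidino]butyl}acrylamide | C=CC(=O)NCCCCNC(=NC(=O)OC(C)(C)C)NC(=O)OC(C)(C)C
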